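Compound numbers used below are those of the steps and of the compound list. Ring atoms C1 to C8a refer to the isochroman-1-one skeleton; unprimed atoms belong to the unit whose C4 carries the aryloxy group (unit A), primed atoms to the unit whose O6′ is the ether oxygen (unit B).

## Analysis of the target

CNP0139537.5 consists of two isochroman-1-one (3,4-dihydroisocoumarin) units with the same substitution pattern: methyl at C3, oxygen at C4, C6, C7 (as methoxy) and C8, and one aromatic hydrogen at C5. The units are joined by a single ether bond from C4 of unit A to O6′ of unit B. Unit A keeps free phenols at C6 and C8; unit B keeps a free secondary alcohol at C4′ and a free phenol at C8′. There are four stereocentres (C3, C4, C3′, C4′), and both units are (3R,4S), which places the C3 methyl group and the C4 oxygen trans on each lactone ring. The sensitive points are the secondary benzylic C4–O bonds, which lie next to C3–H and can be lost by elimination to a conjugated enol lactone, and the 4′-hydroxy δ-lactone, which can contract to a five-membered lactone by acyl shift under base. The difficulties are a penta-substituted benzene ring with three adjacent oxygens beside the carbonyl group, an ether bond at a hindered secondary benzylic carbon of defined configuration, and the need to tell O6 from O8 in two nearly identical halves. The plan rests on the fact that in each unit the ring atoms C4a, C5, C6, C7, C8 and C8a form a 2-methoxyresorcylate. C5 to C8 with their three oxygens correspond to a 1,2,3-trioxygenated buta-1,3-diene, and the C4a–C8a edge with the C1 carbonyl corresponds to an alk-2-ynoate whose chain already carries C4 and C3 with their oxygens and the methyl group. Since both halves share this ring and the (3R,4S) pattern, one benzannulation product can supply both.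

## Retrosynthetic reasoning

**23 to 22.** The last operation only removes two silyl groups, one from O6 of unit A and one from O4′ of unit B. Both are chosen to come off in a single acidic fluoride treatment, because base would endanger the 4′-hydroxy lactone and the benzylic ether.

**22 to 21 and 17.** The C4–O6′ bond is cut, because it is the only bond between the halves and its cleavage gives two monomers with the same ring. C4 is the electrophile and the phenol oxygen O6′ the nucleophile. An ionising (SN1) union was weighed and set aside for three reasons:
- A cation at C4 gets little help from the ring: O6 and O8 are meta to C4a, the para methoxy group is twisted between two ortho substituents, and the ortho carbonyl group withdraws.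
- The cation has H3 beside it and would collapse to the C3=C4 enol lactone.
- The phenol partner offers a nucleophilic C5′ (ortho to O6′, para to O8′) for C-alkylation.

The bond is therefore made by an SN2 displacement under Mitsunobu conditions, which inverts C4. The electrophile must then be the cis (3R,4R) alcohol 21, attacked anti to its 3-methyl group. The nucleophile is 17, whose O6′ is free and acidic while the 8-hydroxyls of both partners are held by hydrogen bonds to the carbonyl groups.

**21 to 17 (through 19 and 18).** 21 differs from 17 in the position of the silyl group (O6 instead of O4) and in the configuration at C4. The silyl switch is made by cleaving the O4 silyl ether (18) and silylating the unchelated, most acidic phenol (19). C4 is then inverted by a Mitsunobu reaction with a small carboxylic acid, whose ester 20 is cleaved under nearly neutral conditions. The gain is that one benzannulation product, 17, feeds both halves, and that each change at C4 is a defined SN2 inversion.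

**17 to 7 and 13.** Three bonds are cut: C4a–C5 and C8–C8a of the benzene ring, and the lactone bond C1–O2. This is the place to cut because the trioxygenated ring is hard to build by substitution of a benzene, whereas diene 13 carries O6, O7 and O8 already in place and ynoate 7 carries C1, C3, C4 and both stereocentres. The forward reaction has to join the CH2 terminus of 13 to the β-carbon of 7, aromatise, and close the lactone through O3 only, which the robust silyl group on O4 ensures.

**7 to 3 and 4 (through 6 and 5).** The bond between the alkyne and the carbinol carbon is cut. In the forward direction acetylide 5, made from 4, adds to the α-silyloxy aldehyde 3 under Felkin–Anh control, which sets the carbinol centre anti to the existing one. The new hydroxyl of 6 is capped with a more robust silyl group than the one on O5, which has to leave first in the benzannulation step.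

**3 to 1 (through 2).** The methyl-bearing stereocentre (later C3 and C3′) is taken from the chiral pool: 1 is silylated and its ester reduced to the aldehyde.

**13 to 8 (through 12, 11, 10 and 9).** The diene is the bis-silyl dienol ether of a 2-methoxy β-keto ester. The methoxy group (later 7-OMe) is placed on 8 by diazo transfer and carbenoid O–H insertion, and two successive O-silylations (enol, then dienolate 12) give 13.

## Alternatives that were turned down

**Alternative 1: carboxylate-directed C–H alkylation with an epoxide.**
- Disconnection: C4a–C4 and C1–O2 of one isochromanone, leading to 2,4-bis(benzyloxy)-3-methoxybenzoic acid A2 and (R)-propylene oxide A3.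
- Forward key step: a divalent palladium carboxylate catalyst with a mono-N-protected amino acid ligand would palladate the only free position ortho to the carboxylate of A2. The aryl–palladium bond would open A3 at its CH2 terminus, and the alkoxide would lactonise to (R)-6,8-bis(benzyloxy)-7-methoxy-3-methylisochroman-1-one A1.
- For it: one step from a simple benzoic acid to the lactone, no regiochemical question, and C3 from an inexpensive chiral epoxide without any diastereoselection. In step economy to the bicyclic skeleton it is clearly stronger than the chosen route.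
- Against it: A1 has a CH2 group at C4, whereas both halves of the target need oxygen there with defined configuration, and in one half that oxygen is the inter-unit ether. It would have to be introduced later by benzylic C–H functionalisation beside C3–H. Radical or cationic intermediates there tend to eliminate across C3–C4, the benzylic CH2 groups of the two benzyl ethers compete, and the trans configuration would rest on substrate control by one methyl group.
- Comparison: the chosen strategy is longer up to the lactone, but it brings the C4 oxygen with its configuration from the open chain, so no oxidation at C4 is needed.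

**Alternative 2: chiral hypervalent iodine oxylactonisation.**
- Disconnection: C3–O2 and C4–O, both across the alkene of methyl 3-methoxy-2,4-bis(pivaloyloxy)-6-[(Z)-prop-1-enyl]benzoate A5.
- Forward key step: a lactate-derived chiral aryl iodine diacetate (a trivalent iodine reagent), with a boron Lewis acid and a carboxylic acid, would activate the alkene. The ester carbonyl oxygen would close the six-membered ring at C3 and an acetoxy group would displace iodine at C4, giving (3R,4S)-4-acetoxy-7-methoxy-3-methyl-6,8-bis(pivaloyloxy)isochroman-1-one A4.
- For it: both stereocentres and both C–O bonds are made in one step on a preformed arene, and the C4 oxygen arrives in the right oxidation state. On this point it is as strong as the chosen strategy and more direct.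
- Against it:
  - The trans product comes from net syn addition (two inversions) to the Z alkene, so any E isomer gives the cis series.
  - The trioxygenated arene, even with two pivalates, can stabilise an open cation at C4 para to the methoxy group, which would erode both diastereo- and enantioselectivity, and the ring itself can be oxidised by the reagent.
  - Closure at C4 instead of C3 would give the five-membered lactone.
  - The chiral reagent is stoichiometric and its face selectivity on this substrate cannot be predicted.
  - A4 carries three acyl groups, whose removal needs base or nucleophiles, the conditions under which a 4-hydroxy lactone contracts. O6 and O8 would emerge undifferentiated, so the phenol partner for the ether would need extra steps.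
- Comparison: the chosen strategy takes its configuration from 1 and from a substrate-controlled addition, uses silyl groups that leave in acid, and delivers O6 free and O8 chelated directly. It pays with a longer open-chain sequence and a cycloaddition not yet run on these partners.

**Alternative 3: monooxygenase ring expansion of an indanone.**
- Disconnection: C1–O2 and O2–C3, that is, the ring oxygen is inserted into 5,7-dihydroxy-6-methoxy-2-methylindan-1-one A7.
- Forward key step: a Baeyer–Villiger monooxygenase would insert oxygen between the ketone carbon and the methyl-bearing carbon while the α-stereocentre of A7 racemises through its enol. This dynamic kinetic resolution would give (R)-6,8-dihydroxy-7-methoxy-3-methylisochroman-1-one A6.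
- For it: no protecting groups, a catalytic oxidation in water with air, and C3 set by the enzyme. In protecting-group economy and mildness it is superior to the chosen route.
- Against it: the enzyme would have to make the secondary alkyl carbon migrate in preference to an electron-rich aryl group, which is the better migrating group in a peracid oxidation. It would also have to accept a trioxygenated, chelated substrate, and racemisation would have to outpace oxidation; none of this follows from the structure. Like A1, A6 lacks the C4 oxygen, so the late benzylic oxidation problem of alternative 1 returns, now on an unprotected, oxidation-prone resorcinol.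
- Comparison: the chosen strategy has the C4 oxygen in place from the start.

Key step: step 9

Remark on the chemistry: in step 3 the Felkin (4,5-anti) adduct 6 is assumed to be the major product and to be separable from its syn epimer by chromatography.

## Route

Step 1
Reactants: 1 methyl (R)-lactate
Product: 2 methyl (R)-2-(triethylsilyloxy)propanoate
Conditions: Et3SiCl, imidazole, CH2Cl2, 0 → 23 °C
Reagents that add atoms: chlorotriethylsilane, CC[Si](Cl)(CC)CC
Why: Silylation of a secondary alcohol with a chlorosilane and imidazole; the stereocentre (later C3 and C3′) is not touched, and the triethylsilyl group is chosen because mild acid removes it in the presence of a tert-butyldimethylsilyl ether.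

Step 2
Reactants: 2 methyl (R)-2-(triethylsilyloxy)propanoate
Product: 3 (R)-2-(triethylsilyloxy)propanal
Conditions: i-Bu2AlH, CH2Cl2, −78 °C; aq. potassium sodium tartrate (KNaC4H4O6)
Reagents that add atoms: none
Why: Partial reduction of an ester by i-Bu2AlH at low temperature: the tetrahedral aluminium hemiacetal survives until work-up, so the aldehyde is not reduced further; the α-silyloxy aldehyde is used crude and at once to avoid epimerisation.

Step 3
Reactants: 3 (R)-2-(triethylsilyloxy)propanal; 4 methyl propiolate
Product: 6 methyl (4S,5R)-4-hydroxy-5-(triethylsilyloxy)hex-2-ynoate, via methyl 3-lithioprop-2-ynoate 5 (not isolated)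
Conditions: 4, LiN(SiMe3)2, THF, −78 °C; then 3, −78 °C; aq. NH4Cl
Reagents that add atoms: none
Why: Deprotonation of the terminal alkyne and 1,2-addition of the lithium acetylide to the aldehyde; with a non-chelating silyl ether and lithium in THF the Felkin–Anh arrangement (C–OSi bond anti to the incoming nucleophile, attack past H) should prevail and set C4 as S (4,5-anti), the minor syn epimer being removed by chromatography.

Step 4
Reactants: 6 methyl (4S,5R)-4-hydroxy-5-(triethylsilyloxy)hex-2-ynoate
Product: 7 methyl (4S,5R)-4-(tert-butyldimethylsilyloxy)-5-(triethylsilyloxy)hex-2-ynoate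
Conditions: t-BuMe2SiOTf, 2,6-lutidine, CH2Cl2, −78 °C
Reagents that add atoms: tert-butyldimethylsilyl trifluoromethanesulfonate, CC(C)(C)[Si](C)(C)OS(=O)(=O)C(F)(F)F
Why: Silylation of a secondary propargylic alcohol with a silyl triflate and a hindered pyridine base at low temperature, which avoids base-induced isomerisation of the γ-hydroxy ynoate and leaves the triethylsilyl ether alone; this group will later keep O4 from lactonising.

Step 5
Reactants: 8 methyl acetoacetate
Product: 9 methyl 2-diazo-3-oxobutanoate
Conditions: 4-AcNHC6H4SO2N3, Et3N, MeCN, 0 → 23 °C
Reagents that add atoms: 4-acetamidobenzenesulfonyl azide, CC(=O)Nc1ccc(cc1)S(=O)(=O)N=[N+]=[N-]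
Why: Regitz diazo transfer from a sulfonyl azide to the active methylene group of a β-keto ester.

Step 6
Reactants: 9 methyl 2-diazo-3-oxobutanoate
Product: 10 methyl 2-methoxy-3-oxobutanoate
Conditions: Rh2(OAc)4 (1 mol %), MeOH, CH2Cl2, 40 °C
Reagents that add atoms: methanol, CO
Why: Rh2(OAc)4 decomposes the diazo compound to a divalent rhodium carbenoid, which inserts into the O–H bond of methanol (carbenoid O–H insertion) and so places the methoxy group that becomes 7-OMe.

Step 7
Reactants: 10 methyl 2-methoxy-3-oxobutanoate
Product: 11 methyl 2-methoxy-3-(trimethylsilyloxy)but-2-enoate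
Conditions: Me3SiCl, Et3N, toluene, 23 °C
Reagents that add atoms: chlorotrimethylsilane, C[Si](C)(C)Cl
Why: O-Silylation of the enolised β-keto ester with a chlorosilane and triethylamine gives the conjugated silyl enol ether; the double-bond geometry is of no consequence.

Step 8
Reactants: 11 methyl 2-methoxy-3-(trimethylsilyloxy)but-2-enoate
Product: 13 1,2-dimethoxy-1,3-bis(trimethylsilyloxy)buta-1,3-diene, via lithium dienolate 12 (not isolated)
Conditions: LiN(i-Pr)2, THF, −78 °C; then Me3SiCl, −78 → 0 °C
Reagents that add atoms: chlorotrimethylsilane, C[Si](C)(C)Cl
Why: LiN(i-Pr)2 removes a proton from the γ-methyl group of the vinylogous ester and O-silylation of the dienolate gives the 1-alkoxy-1,3-bis(silyloxy)diene, the standard two-stage route to such dienes; the moisture-sensitive product is used directly after removal of the volatiles.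

Step 9
Reactants: 7 methyl (4S,5R)-4-(tert-butyldimethylsilyloxy)-5-(triethylsilyloxy)hex-2-ynoate; 13 1,2-dimethoxy-1,3-bis(trimethylsilyloxy)buta-1,3-diene
Product: 17 (3R,4S)-4-(tert-butyldimethylsilyloxy)-6,8-dihydroxy-7-methoxy-3-methylisochroman-1-one, via cycloadduct 14 (not isolated), via silylated benzoate 15 (not isolated), via hydroxy ester 16 (not isolated)
Conditions: 13 (3 equiv), toluene, 110 °C (sealed tube); then PPTS, MeOH, 23 °C; then CSA (cat.), toluene, 60 °C
Reagents that add atoms: none
Why: A normal-electron-demand Diels–Alder reaction (possibly asynchronous, with Mukaiyama–Michael character) joins the nucleophilic CH2 terminus of 13 to the β-carbon of the ynoate (C4a–C5) and the ketene acetal carbon to the α-carbon (C8–C8a), the orientation in which the largest HOMO coefficient of the diene meets the largest LUMO coefficient of the ynoate. Cycloadduct 14 is a cyclohexa-1,4-diene with a mixed silyl methyl ketal at the future C8, and 1,4-elimination of methanol across C8 and the doubly allylic C5–H aromatises it to 15. The closest known reaction type is the Diels–Alder benzannulation of 1-alkoxy-1,3-bis(silyloxy)dienes with alkynoates to resorcylates, here with an extra 2-methoxy group on the diene and a branched γ,δ-bis(silyloxy) chain on the ynoate. The benzene ring is closed by the [4+2] cycloaddition followed by aromatisation; the lactone ring is closed after acidic methanolysis of the two aryl trimethylsilyl ethers and the triethylsilyl ether (16) by attack of the C3 hydroxyl on the neighbouring ester, a 6-exo-trig acyl substitution driven by acid and by removal of methanol. No stereocentre is formed: C3 and C4 come unchanged from 7, since neither C–O bond is broken. The step needs regioselectivity, which polarity matching secures, and chemoselectivity among the silyl ethers, which the order of acid lability secures (aryl trimethylsilyl and secondary triethylsilyl well ahead of secondary tert-butyldimethylsilyl); the surviving silyl ether on O4 rules out the five-membered lactone. The product has O6 free and O8 hydrogen-bonded to the carbonyl group, as the later steps require.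

Step 10
Reactants: 17 (3R,4S)-4-(tert-butyldimethylsilyloxy)-6,8-dihydroxy-7-methoxy-3-methylisochroman-1-one
Product: 18 (3R,4S)-4,6,8-trihydroxy-7-methoxy-3-methylisochroman-1-one
Conditions: 48% aq. HF, MeCN, 0 → 23 °C
Reagents that add atoms: none
Why: Cleavage of a secondary alkyl silyl ether by aqueous HF in acetonitrile; the medium is acidic, so the freed 4-hydroxy lactone should not undergo the base-induced acyl shift to O4, and the benzylic C–O bond, deactivated by the ortho carbonyl group, should not ionise.

Step 11
Reactants: 18 (3R,4S)-4,6,8-trihydroxy-7-methoxy-3-methylisochroman-1-one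
Product: 19 (3R,4S)-4,8-dihydroxy-7-methoxy-3-methyl-6-(triisopropylsilyloxy)isochroman-1-one
Conditions: i-Pr3SiCl, imidazole, DMF, 0 °C
Reagents that add atoms: chlorotriisopropylsilane, CC(C)[Si](Cl)(C(C)C)C(C)C
Why: Silylation of a phenol with a bulky chlorosilane and imidazole: the unchelated, more acidic 6-OH reacts, whereas the 8-OH is held in a hydrogen bond to the lactone carbonyl and the hindered secondary 4-OH reacts much more slowly with a triisopropylsilyl chloride.

Step 12
Reactants: 19 (3R,4S)-4,8-dihydroxy-7-methoxy-3-methyl-6-(triisopropylsilyloxy)isochroman-1-one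
Product: 21 (3R,4R)-4,8-dihydroxy-7-methoxy-3-methyl-6-(triisopropylsilyloxy)isochroman-1-one, via cis formate 20 (not isolated)
Conditions: HCO2H, PPh3, DIAD, THF, 0 → 23 °C; then KHCO3, MeOH/H2O, 0 °C
Reagents that add atoms: formic acid, O=CO
Why: Mitsunobu inversion: the alkoxyphosphonium ion formed from the 4-OH is displaced by formate in an SN2 step, which turns C4 from S to R (oxygen now cis to the methyl group), and the labile formate is removed by bicarbonate methanolysis without isolation; formate is chosen because it is small (it must enter on the face of the 3-methyl group) and leaves under nearly neutral conditions, and H3 is syn to the leaving group, so anti elimination is not available.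

Step 13
Reactants: 21 (3R,4R)-4,8-dihydroxy-7-methoxy-3-methyl-6-(triisopropylsilyloxy)isochroman-1-one; 17 (3R,4S)-4-(tert-butyldimethylsilyloxy)-6,8-dihydroxy-7-methoxy-3-methylisochroman-1-one
Product: 22 (3R,4S)-4-{[(3R,4S)-4-(tert-butyldimethylsilyloxy)-8-hydroxy-7-methoxy-3-methyl-1-oxoisochroman-6-yl]oxy}-8-hydroxy-7-methoxy-3-methyl-6-(triisopropylsilyloxy)isochroman-1-one
Conditions: PPh3, DIAD, toluene, 0 → 23 °C
Reagents that add atoms: none
Why: Mitsunobu etherification of a secondary benzylic alcohol with a phenol: the 6-OH of 17 (a para-acyl phenol, acidic enough to protonate the betaine) displaces the alkoxyphosphonium ion of 21 by SN2 from the face opposite the 3-methyl group, which returns C4 to S and gives the trans ether; the 8-OH groups of both partners are chelated, less acidic and hindered, and the ortho carbonyl group disfavours ionisation at C4, so inversion should be clean.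

Step 14
Reactants: 22 (3R,4S)-4-{[(3R,4S)-4-(tert-butyldimethylsilyloxy)-8-hydroxy-7-methoxy-3-methyl-1-oxoisochroman-6-yl]oxy}-8-hydroxy-7-methoxy-3-methyl-6-(triisopropylsilyloxy)isochroman-1-one
Product: 23 (3R,4S)-4-{[(3R,4S)-4,8-dihydroxy-7-methoxy-3-methyl-1-oxoisochroman-6-yl]oxy}-6,8-dihydroxy-7-methoxy-3-methylisochroman-1-one (CNP0139537.5)
Conditions: HF·pyridine, pyridine/THF, 0 → 23 °C
Reagents that add atoms: none
Why: Global desilylation with buffered HF·pyridine removes the aryl triisopropylsilyl ether and the secondary tert-butyldimethylsilyl ether in one operation; a basic fluoride source is avoided because it would invite the acyl shift of the 4′-hydroxy lactone and elimination at C4.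

## Compound list

1 | methyl (R)-lactate | C[C@@H](O)C(=O)OC | starting material
2 | methyl (R)-2-(triethylsilyloxy)propanoate | C[C@@H](O[Si](CC)(CC)CC)C(=O)OC | intermediate
3 | (R)-2-(triethylsilyloxy)propanal | C[C@@H](O[Si](CC)(CC)CC)C=O | intermediate
4 | methyl propiolate | C#CC(=O)OC | starting material
5 | methyl 3-lithioprop-2-ynoate | [Li]C#CC(=O)OC | intermediate (not isolated)
6 | methyl (4S,5R)-4-hydroxy-5-(triethylsilyloxy)hex-2-ynoate | C[C@@H](O[Si](CC)(CC)CC)[C@@H](O)C#CC(=O)OC | intermediate
7 | methyl (4S,5R)-4-(tert-butyldimethylsilyloxy)-5-(triethylsilyloxy)hex-2-ynoate | C[C@@H](O[Si](CC)(CC)CC)[C@@H](O[Si](C)(C)C(C)(C)C)C#CC(=O)OC | intermediate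
8 | methyl acetoacetate | CC(=O)CC(=O)OC | starting material
9 | methyl 2-diazo-3-oxobutanoate | CC(=O)C(=[N+]=[N-])C(=O)OC | intermediate
10 | methyl 2-methoxy-3-oxobutanoate | CC(=O)C(OC)C(=O)OC | intermediate
11 | methyl 2-methoxy-3-(trimethylsilyloxy)but-2-enoate (E/Z mixture) | CC(O[Si](C)(C)C)=C(OC)C(=O)OC | intermediate
12 | lithium 1,2-dimethoxy-3-(trimethylsilyloxy)buta-1,3-dien-1-olate | C=C(O[Si](C)(C)C)C(OC)=C(OC)O[Li] | intermediate (not isolated)
13 | 1,2-dimethoxy-1,3-bis(trimethylsilyloxy)buta-1,3-diene | C=C(O[Si](C)(C)C)C(OC)=C(OC)O[Si](C)(C)C | intermediate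
14 | methyl 2-[(1S,2R)-1-(tert-butyldimethylsilyloxy)-2-(triethylsilyloxy)propyl]-5,6-dimethoxy-4,6-bis(trimethylsilyloxy)cyclohexa-1,4-diene-1-carboxylate (mixture at the ketal carbon) | C[C@@H](O[Si](CC)(CC)CC)[C@@H](O[Si](C)(C)C(C)(C)C)C1=C(C(=O)OC)C(OC)(O[Si](C)(C)C)C(OC)=C(O[Si](C)(C)C)C1 | intermediate (not isolated)
15 | methyl 6-[(1S,2R)-1-(tert-butyldimethylsilyloxy)-2-(triethylsilyloxy)propyl]-3-methoxy-2,4-bis(trimethylsilyloxy)benzoate | C[C@@H](O[Si](CC)(CC)CC)[C@@H](O[Si](C)(C)C(C)(C)C)c1cc(O[Si](C)(C)C)c(OC)c(O[Si](C)(C)C)c1C(=O)OC | intermediate (not isolated)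
16 | methyl 6-[(1S,2R)-1-(tert-butyldimethylsilyloxy)-2-hydroxypropyl]-2,4-dihydroxy-3-methoxybenzoate | C[C@@H](O)[C@@H](O[Si](C)(C)C(C)(C)C)c1cc(O)c(OC)c(O)c1C(=O)OC | intermediate (not isolated)
17 | (3R,4S)-4-(tert-butyldimethylsilyloxy)-6,8-dihydroxy-7-methoxy-3-methylisochroman-1-one | COc1c(O)cc2c(c1O)C(=O)O[C@H](C)[C@H]2O[Si](C)(C)C(C)(C)C | intermediate
18 | (3R,4S)-4,6,8-trihydroxy-7-methoxy-3-methylisochroman-1-one | COc1c(O)cc2c(c1O)C(=O)O[C@H](C)[C@H]2O | intermediate
19 | (3R,4S)-4,8-dihydroxy-7-methoxy-3-methyl-6-(triisopropylsilyloxy)isochroman-1-one | COc1c(O[Si](C(C)C)(C(C)C)C(C)C)cc2c(c1O)C(=O)O[C@H](C)[C@H]2O | intermediate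
20 | (3R,4R)-8-hydroxy-7-methoxy-3-methyl-1-oxo-6-(triisopropylsilyloxy)isochroman-4-yl formate | COc1c(O[Si](C(C)C)(C(C)C)C(C)C)cc2c(c1O)C(=O)O[C@H](C)[C@@H]2OC=O | intermediate (not isolated)
21 | (3R,4R)-4,8-dihydroxy-7-methoxy-3-methyl-6-(triisopropylsilyloxy)isochroman-1-one | COc1c(O[Si](C(C)C)(C(C)C)C(C)C)cc2c(c1O)C(=O)O[C@H](C)[C@@H]2O | intermediate
22 | (3R,4S)-4-{[(3R,4S)-4-(tert-butyldimethylsilyloxy)-8-hydroxy-7-methoxy-3-methyl-1-oxoisochroman-6-yl]oxy}-8-hydroxy-7-methoxy-3-methyl-6-(triisopropylsilyloxy)isochroman-1-one | COc1c(O[Si](C(C)C)(C(C)C)C(C)C)cc2c(c1O)C(=O)O[C@H](C)[C@H]2Oc1cc2c(c(O)c1OC)C(=O)O[C@H](C)[C@H]2O[Si](C)(C)C(C)(C)C | intermediate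
23 | (3R,4S)-4-{[(3R,4S)-4,8-dihydroxy-7-methoxy-3-methyl-1-oxoisochroman-6-yl]oxy}-6,8-dihydroxy-7-methoxy-3-methylisochroman-1-one (CNP0139537.5) | COc1c(O)cc2c(c1O)C(=O)O[C@H](C)[C@H]2Oc1cc2c(c(O)c1OC)C(=O)O[C@H](C)[C@H]2O | target

## Step count and least certain steps

Total step count: 14. Longest linear sequence: 10 steps (steps 1–4 and 9–14 from 1; equally steps 5–8 and 9–14 from 8). Compound 17 is used twice, in steps 10 and 13.

**Step 9 (key step).**
- Risk: the cycloaddition may be too slow. The ynoate is hindered at its β-carbon by the branched silyloxy chain, the acyclic diene has to reach its s-cis conformer, and at the temperature needed the diene can be consumed by silyl transfer, hydrolysis or polymerisation. In the acid stage, premature loss of the benzylic silyl ether would open the way to closure of the five-membered lactone.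
- Fallback: the acyclic diene is replaced by a ring-locked one, and aromatisation by elimination is replaced by a retro-Diels–Alder step. The fallback sets out from 7. Purchased 5,5-dimethylcyclohexane-1,3-dione F1 would be taken by diazo transfer to 2-diazo-5,5-dimethylcyclohexane-1,3-dione F2, then by Rh2(OAc)4-catalysed O–H insertion into methanol to 2-methoxy-5,5-dimethylcyclohexane-1,3-dione F3. Double O-silylation (Me3SiCl, Et3N; then LiN(i-Pr)2, Me3SiCl) would give 2-methoxy-5,5-dimethyl-1,3-bis(trimethylsilyloxy)cyclohexa-1,3-diene F4. Heated with 7 (xylene, 140 °C), F4 should give methyl 3-[(1S,2R)-1-(tert-butyldimethylsilyloxy)-2-(triethylsilyloxy)propyl]-6-methoxy-8,8-dimethyl-1,5-bis(trimethylsilyloxy)bicyclo[2.2.2]octa-2,5-diene-2-carboxylate F5. F5 loses 2-methylpropene by retro-Diels–Alder reaction (Alder–Rickert sequence) and so comes back to the route at 15, from which the acid stages of step 9 lead to 17. The regiochemistry is the same, since the unsubstituted diene terminus again bonds to the β-carbon of the ynoate.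

**Step 13.**
- Risk: displacement at C4 of 21 may be slow. The carbon is secondary and benzylic, it lies between C3 and the peri C5–H, the phenol has an ortho methoxy group, and the phosphonium leaving group is bulky. Anti elimination of H3 with the activated oxygen could then take over, and partial ionisation would erode the configuration at C4.
- Fallback: activation and displacement are separated. It sets out from 21, which would be converted with retention (MsCl, Et3N, CH2Cl2, −20 °C) into (3R,4R)-8-hydroxy-7-methoxy-3-methyl-1-oxo-6-(triisopropylsilyloxy)isochroman-4-yl methanesulfonate F6. Displacement by the caesium phenoxide of 17 (Cs2CO3, MeCN, 23 °C) would proceed with inversion and come back to the route at 22. The leaving group is smaller, and the phenoxide of a para-acyl phenol is a weak base, which limits elimination.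

**Step 12.**
- Risk: the nucleophile has to enter on the face of the 3-methyl group, so displacement of the alkoxyphosphonium ion may stall or proceed with loss of stereochemical integrity. During cleavage of the formate, the cis 4-hydroxy lactone may undergo ring contraction by acyl shift if the medium is too basic.
- Fallback: a sulfonate inversion without phosphorus reagents. It sets out from 19, which would be mesylated with retention to (3R,4S)-8-hydroxy-7-methoxy-3-methyl-1-oxo-6-(triisopropylsilyloxy)isochroman-4-yl methanesulfonate F7. Displacement with HCO2Cs and 18-crown-6 in toluene at 80 °C (SN2, inversion; H3 is syn to the leaving group) would come back to the route at 20, which is methanolysed as in step 12.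

**Step 3.**
- Risk: poor facial selectivity, since a lithium acetylide is small and a triethylsilyl ether enforces the Felkin–Anh arrangement only moderately. Partial epimerisation of aldehyde 3 before addition would erode enantiopurity.
- Fallback: the syn epimer is used instead of discarded, so that the configuration of the unit A half comes from the open chain and not from an inversion. It sets out from 3.
  - The syn adduct methyl (4R,5R)-4-hydroxy-5-(triethylsilyloxy)hex-2-ynoate F8, separated in step 3, would be silylated as in step 4 to methyl (4R,5R)-4-(tert-butyldimethylsilyloxy)-5-(triethylsilyloxy)hex-2-ynoate F9.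
  - Under the conditions of step 9, F9 would pass through methyl 2-[(1R,2R)-1-(tert-butyldimethylsilyloxy)-2-(triethylsilyloxy)propyl]-5,6-dimethoxy-4,6-bis(trimethylsilyloxy)cyclohexa-1,4-diene-1-carboxylate F10, methyl 6-[(1R,2R)-1-(tert-butyldimethylsilyloxy)-2-(triethylsilyloxy)propyl]-3-methoxy-2,4-bis(trimethylsilyloxy)benzoate F11 and methyl 6-[(1R,2R)-1-(tert-butyldimethylsilyloxy)-2-hydroxypropyl]-2,4-dihydroxy-3-methoxybenzoate F12 to (3R,4R)-4-(tert-butyldimethylsilyloxy)-6,8-dihydroxy-7-methoxy-3-methylisochroman-1-one F13.
  - Desilylation as in step 10 would give (3R,4R)-4,6,8-trihydroxy-7-methoxy-3-methylisochroman-1-one F14, and silylation as in step 11 would come back to the route at 21.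
  - The anti adduct 6 then serves only the unit B half (17). A mixture of the two epimers is consumed in full if it is close to equal, and step 12 is bypassed for that material.

## Further compounds

F1 | step 9 | 5,5-dimethylcyclohexane-1,3-dione | CC1(C)CC(=O)CC(=O)C1
F2 | step 9 | 2-diazo-5,5-dimethylcyclohexane-1,3-dione | CC1(C)CC(=O)C(=[N+]=[N-])C(=O)C1
F3 | step 9 | 2-methoxy-5,5-dimethylcyclohexane-1,3-dione | COC1C(=O)CC(C)(C)CC1=O
F4 | step 9 | 2-methoxy-5,5-dimethyl-1,3-bis(trimethylsilyloxy)cyclohexa-1,3-diene | COC1=C(O[Si](C)(C)C)CC(C)(C)C=C1O[Si](C)(C)C
F5 | step 9 | methyl 3-[(1S,2R)-1-(tert-butyldimethylsilyloxy)-2-(triethylsilyloxy)propyl]-6-methoxy-8,8-dimethyl-1,5-bis(trimethylsilyloxy)bicyclo[2.2.2]octa-2,5-diene-2-carboxylate | C[C@@H](O[Si](CC)(CC)CC)[C@@H](O[Si](C)(C)C(C)(C)C)C1=C(C(=O)OC)C2(O[Si](C)(C)C)CC(C)(C)C1C(O[Si](C)(C)C)=C2OC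
F6 | step 13 | (3R,4R)-8-hydroxy-7-methoxy-3-methyl-1-oxo-6-(triisopropylsilyloxy)isochroman-4-yl methanesulfonate | COc1c(O[Si](C(C)C)(C(C)C)C(C)C)cc2c(c1O)C(=O)O[C@H](C)[C@@H]2OS(C)(=O)=O
F7 | step 12 | (3R,4S)-8-hydroxy-7-methoxy-3-methyl-1-oxo-6-(triisopropylsilyloxy)isochroman-4-yl methanesulfonate | COc1c(O[Si](C(C)C)(C(C)C)C(C)C)cc2c(c1O)C(=O)O[C@H](C)[C@H]2OS(C)(=O)=O
F8 | step 3 | methyl (4R,5R)-4-hydroxy-5-(triethylsilyloxy)hex-2-ynoate | C[C@@H](O[Si](CC)(CC)CC)[C@H](O)C#CC(=O)OC
F9 | step 3 | methyl (4R,5R)-4-(tert-butyldimethylsilyloxy)-5-(triethylsilyloxy)hex-2-ynoate | C[C@@H](O[Si](CC)(CC)CC)[C@H](O[Si](C)(C)C(C)(C)C)C#CC(=O)OC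
F10 | step 3 | methyl 2-[(1R,2R)-1-(tert-butyldimethylsilyloxy)-2-(triethylsilyloxy)propyl]-5,6-dimethoxy-4,6-bis(trimethylsilyloxy)cyclohexa-1,4-diene-1-carboxylate | C[C@@H](O[Si](CC)(CC)CC)[C@H](O[Si](C)(C)C(C)(C)C)C1=C(C(=O)OC)C(OC)(O[Si](C)(C)C)C(OC)=C(O[Si](C)(C)C)C1
F11 | step 3 | methyl 6-[(1R,2R)-1-(tert-butyldimethylsilyloxy)-2-(triethylsilyloxy)propyl]-3-methoxy-2,4-bis(trimethylsilyloxy)benzoate | C[C@@H](O[Si](CC)(CC)CC)[C@H](O[Si](C)(C)C(C)(C)C)c1cc(O[Si](C)(C)C)c(OC)c(O[Si](C)(C)C)c1C(=O)OC
F12 | step 3 | methyl 6-[(1R,2R)-1-(tert-butyldimethylsilyloxy)-2-hydroxypropyl]-2,4-dihydroxy-3-methoxybenzoate | C[C@@H](O)[C@H](O[Si](C)(C)C(C)(C)C)c1cc(O)c(OC)c(O)c1C(=O)OC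
F13 | step 3 | (3R,4R)-4-(tert-butyldimethylsilyloxy)-6,8-dihydroxy-7-methoxy-3-methylisochroman-1-one | COc1c(O)cc2c(c1O)C(=O)O[C@H](C)[C@@H]2O[Si](C)(C)C(C)(C)C
F14 | step 3 | (3R,4R)-4,6,8-trihydroxy-7-methoxy-3-methylisochroman-1-one | COc1c(O)cc2c(c1O)C(=O)O[C@H](C)[C@@H]2O
A1 | alternative 1 | (R)-6,8-bis(benzyloxy)-7-methoxy-3-methylisochroman-1-one | COc1c(OCc3ccccc3)cc2c(c1OCc4ccccc4)C(=O)O[C@H](C)C2
A2 | alternative 1 | 2,4-bis(benzyloxy)-3-methoxybenzoic acid | COc1c(OCc2ccccc2)ccc(C(=O)O)c1OCc1ccccc1
A3 | alternative 1 | (R)-propylene oxide | C[C@@H]1CO1
A4 | alternative 2 | (3R,4S)-4-acetoxy-7-methoxy-3-methyl-6,8-bis(pivaloyloxy)isochroman-1-one | COc1c(OC(=O)C(C)(C)C)cc2c(c1OC(=O)C(C)(C)C)C(=O)O[C@H](C)[C@H]2OC(C)=O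
A5 | alternative 2 | methyl 3-methoxy-2,4-bis(pivaloyloxy)-6-[(Z)-prop-1-enyl]benzoate | COC(=O)c1c(/C=C\C)cc(OC(=O)C(C)(C)C)c(OC)c1OC(=O)C(C)(C)C
A6 | alternative 3 | (R)-6,8-dihydroxy-7-methoxy-3-methylisochroman-1-one | COc1c(O)cc2c(c1O)C(=O)O[C@H](C)C2
A7 | alternative 3 | 5,7-dihydroxy-6-methoxy-2-methylindan-1-one (racemic) | COc1c(O)cc2c(c1O)C(=O)C(C)C2
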